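The runs come from a simulation for substances that don't exist; noise was put on by code.

The meeting opened on late times: at 30.0 min Thursday's run read electrophile 58.3% and product 27.9%, and the two peaks do not add up to the charge.

| flask | electrophile | nucleophile | free base | remark | time |
|---|---|---|---|---|---|
| Friday's | 10 mM | 26 mM | 30 mM | run made earlier |  |
| Thursday's | 15 mM | 26 mM | 30 mM | run made earlier |  |
| Tuesday's | 20 mM | 26 mM | 60 mM | run made earlier |  |
| flask | 20 mM | 26.0 mM | 30.0 mM |  | 30 min |

- Friday's (time / min: electrophile / %, product / %): 3.00: 92.2, 3.4; 5.00: 86.7, 6.8; 8.00: 79.5, 9.8; 12.0: 76.0, 13.7; 20.0: 63.4, 21.6; 40.0: 50.6, 36.1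
- Thursday's (time / min: electrophile / %, product / %): 2.50: 92.3, 3.5; 8.00: 81.1, 11.0; 12.0: 73.7, 16.5; 20.0: 66.0, 21.2; 30.0: 58.3, 27.9; 40.0: 51.4, 35.8
- Tuesday's (time / min: electrophile / %, product / %): 3.00: 90.5, 3.1; 10.0: 76.2, 12.0; 15.0: 73.2, 17.1; 25.0: 62.4, 24.1; 40.0: 55.1, 34.1

(standard deviation of a reading: 1 percentage point)

1. part of the electrophile that has reacted at 30 min
2. share of the unused nucleophile that is free and not bound as protonated nucleophile, at 30 min

- a reading or a percentage of product counts all its forms, free or not
- what has gone from electrophile into another species counts as reacted, even if it can come back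
- the earlier runs do not show how much of nucleophile is bound; that part of a forecast is a guess

I, taking the minutes, proposed splitting what has reacted into product and that gap. Let g be the gap over the electrophile remaining, from Thursday's reading 0.237. Let τ, the product time, be the time in which electrophile plus gap falls by the factor e, a pseudo-first-order time constant read from the same reading at 26 mM of nucleophile: 91.7 min. With t the time, the reacted part is c = 1 − exp(−t/τ)/(1 + g). I assumed that τ varies inversely with the nucleophile charge; Friday's, Thursday's and Tuesday's runs each held 26 mM, so this stayed an assumption. For the flask at 30 min I committed to 41.7%, which simply returns Thursday's reading and assumes that 20 mM of electrophile leaves the percentages unmoved. I offered no figure for fr, the asked share of the unused nucleophile that is free.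

The forecast gave c = 41% (38% to 44%) and fr = 90% (70% to 99%), arguing: “Tuesday's run is closest to the flask.” It stood 0.7 percentage points below my figure.

The flask gave c = 40.5% and fr = 85.1%.

    electrophile + nucleophile → acid set free + product (k = 0.590 M⁻¹ min⁻¹)
    nucleophile + acid set free ⇌ protonated nucleophile, settled at all times (K = 1200 M⁻¹)
    acid set free + free base ⇌ salt of the base (K = 4.90 × 10⁵ M⁻¹, k = 32.0 M⁻¹ min⁻¹)
    free base + product ⇌ idle adduct, settled at all times (K = 160 M⁻¹)
    electrophile ⇌ dormant form (K = 0.210, k = 0.0190 min⁻¹)

In the flask, τ puts product at 27.9% at 30.0 min; it held 27.4%, idle adduct counted, and the gap was the dormant form, 13.1%. For the neighbouring flask, charged with 44 mM of nucleophile, the assumed inverse rule shortens τ to 54.2 min, and g is kept as read. The reckoning then gives c = 53.5%, and that flask gave 52.8%, with 47% of its electrophile still there and 41.7% as product, idle adduct counted.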